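**Plan**
- Labels used throughout: C1 = CH(OBz) next to the quaternary carbon, C2=C3, C4 = CH(OBz), C5 = CH(OH), C6 = C(OH), C7 = CH2OH. The retrosynthesis first removes the two silyl ethers (O5, O7) and the two benzoyl groups, then cuts the C1–O and C4–O bonds together: the cis-1,4-dioxygenated C1–C2=C3–C4 segment of the cyclohexene is the reduced form of a 1,2-dioxine ring bridging C1 and C4 (a 2,3-dioxabicyclo[2.2.2]oct-5-ene), that is, a cyclohexa-1,3-diene plus O2.
- The diene is traced back through two HBr eliminations and a Br2 addition to a C2=C3 cyclohexene, the C5–O bond to an SN2 epoxide opening, the C5/C6 oxirane to an allylic alcohol, and the C1–C6 and C4–C5 ring bonds to a butadiene/methyl propiolate Diels–Alder reaction.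
- Forward order of rings: carbocycle (step 1), temporary oxirane on C5/C6 (step 3), temporary peroxide bridge C1–O–O–C4 (step 9); no other ring is made.
- Stereochemistry: C6 and C5 come from a Sharpless epoxidation with D-(−)-diethyl tartrate followed by invertive benzoate delivery at C5 (trans-diol). C1 and C4 come from suprafacial singlet-oxygen addition to the diene face that carries the free C6 hydroxyl and lies opposite the two silyl-protected substituents.

Key step: step 9

Remark: TBS = tert-butyldimethylsilyl; locants inside compound names are systematic, whereas C1–C7 in the text always mean the labels above.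
Remark on the chemistry: Br2 may add to give either anti 2,3-dibromide, and either HBr may be lost first. Compound 9 is drawn as the (2S,3S) adduct and compound 10 as the C1=C2 allylic bromide; the alternatives converge on the same diene 11.

**Route**

Step 1
Reactants: 1 buta-1,3-diene; 2 methyl propiolate
Product: 3 methyl cyclohexa-1,4-diene-1-carboxylate
Conditions: hydroquinone (cat.), toluene, sealed tube, 110 °C
Reagents that add atoms: none
Why: Thermal Diels–Alder [4+2] cycloaddition of the s-cis diene to the electron-poor alkyne gives the skipped cyclohexadiene directly, with no regiochemical or stereochemical issue because the diene is symmetrical and no stereocenter forms.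

Step 2
Reactants: 3 methyl cyclohexa-1,4-diene-1-carboxylate
Product: 4 (cyclohexa-1,4-dien-1-yl)methanol
Conditions: iBu2AlH (2.3 equiv), CH2Cl2, −78 → 0 °C; aq. potassium sodium tartrate
Reagents that add atoms: none
Why: 1,2-Reduction of the conjugated ester by the aluminium hydride gives the allylic alcohol and leaves both ring alkenes in place.

Step 3
Reactants: 4 (cyclohexa-1,4-dien-1-yl)methanol
Product: 5 [(1R,6R)-7-oxabicyclo[4.1.0]hept-3-en-1-yl]methanol (oxirane on C5/C6, C2=C3 alkene intact)
Conditions: Ti(OiPr)4 (10 mol %), D-(−)-diethyl tartrate (12 mol %), tBuOOH (2 equiv, isooctane), 4 Å MS, CH2Cl2, −20 °C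
Reagents that add atoms: tert-butyl hydroperoxide, CC(C)(C)OO
Why: Sharpless asymmetric epoxidation delivers oxygen only to the allylic C5=C6 alkene (the C2=C3 alkene is bishomoallylic and not directed), and the D-(−)-tartrate ligand should select the face that makes C5 and C6 both R, the mirror image of the sense that L-(+)-tartrate gives with 1-cyclohexenylmethanol.

Step 4
Reactants: 5 [(1R,6R)-7-oxabicyclo[4.1.0]hept-3-en-1-yl]methanol
Product: 6 (1S,6R)-6-hydroxy-6-(hydroxymethyl)cyclohex-3-en-1-yl benzoate (benzoate on C5, trans to the C6 hydroxyl)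
Conditions: Ti(OiPr)4 (1.5 equiv), PhCO2H (1.3 equiv), CH2Cl2, rt; aq. tartaric acid work-up
Reagents that add atoms: benzoic acid, OC(=O)c1ccccc1
Why: Titanium-mediated C3-selective opening of a 2,3-epoxy alcohol: within the titanium alkoxide chelate the benzoate attacks the secondary C5 by SN2 with inversion while the C6–O bond stays intact, so C5 becomes S and the C5/C6 oxygens end up trans.

Step 5
Reactants: 6 (1S,6R)-6-hydroxy-6-(hydroxymethyl)cyclohex-3-en-1-yl benzoate
Product: 7 (1R,2S)-1-(hydroxymethyl)cyclohex-4-ene-1,2-diol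
Conditions: K2CO3 (0.3 equiv), MeOH, rt
Reagents that add atoms: none
Why: Zemplén-type transesterification removes the benzoate (including any that has migrated to O7) without touching a stereocenter, so the regiochemistry of acyl migration in step 4 becomes irrelevant.

Step 6
Reactants: 7 (1R,2S)-1-(hydroxymethyl)cyclohex-4-ene-1,2-diol
Product: 8 (1R,6S)-6-(TBS-oxy)-1-[(TBS-oxy)methyl]cyclohex-3-en-1-ol (silyl ethers on O5 and O7, tertiary C6–OH free)
Conditions: TBSCl (2.5 equiv), imidazole, DMAP (cat.), DMF, rt → 45 °C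
Reagents that add atoms: tert-butyldimethylsilyl chloride, CC(C)(C)[Si](C)(C)Cl
Why: Imidazole-promoted silylation protects the primary and the secondary hydroxyl, while the tertiary C6 hydroxyl does not react with a silyl chloride under these conditions.

Step 7
Reactants: 8 (1R,6S)-6-(TBS-oxy)-1-[(TBS-oxy)methyl]cyclohex-3-en-1-ol
Product: 9 (1R,2S,4S,5S)-4,5-dibromo-2-(TBS-oxy)-1-[(TBS-oxy)methyl]cyclohexan-1-ol (trans bromines on C2 and C3)
Conditions: Br2 (1.05 equiv), CH2Cl2, −78 °C
Reagents that add atoms: bromine, BrBr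
Why: Electrophilic anti addition through a bromonium ion gives the trans-diaxial dibromide (Fürst–Plattner opening); the silyl ethers tolerate Br2 in CH2Cl2 at low temperature, and the new C2/C3 centers are removed again in step 8.

Step 8
Reactants: 9 (1R,2S,4S,5S)-4,5-dibromo-2-(TBS-oxy)-1-[(TBS-oxy)methyl]cyclohexan-1-ol
Product: 11 (1R,6S)-6-(TBS-oxy)-1-[(TBS-oxy)methyl]cyclohexa-2,4-dien-1-ol, via allylic bromide 10 (not isolated)
Conditions: DBU (5 equiv), THF, 50 °C, dark
Reagents that add atoms: none
Why: Two successive E2 dehydrobrominations, each taking an antiperiplanar hydrogen from the C1 or C4 methylene group, are the standard entry from 4,5-dibromocyclohexane-1,2-diol derivatives to 5,6-dioxygenated cyclohexa-1,3-dienes; C5 and C6 are untouched and base-induced aromatisation is blocked because C6 carries no hydrogen.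

Step 9
Reactants: 11 (1R,6S)-6-(TBS-oxy)-1-[(TBS-oxy)methyl]cyclohexa-2,4-dien-1-ol
Product: 12 (1S,4R,7S,8S)-8-(TBS-oxy)-7-[(TBS-oxy)methyl]-2,3-dioxabicyclo[2.2.2]oct-5-en-7-ol (peroxide bridge from C1 to C4 on the face of the C6 hydroxyl)
Conditions: O2, 5,10,15,20-tetraphenylporphyrin (1 mol %), CH2Cl2, −30 °C, visible light
Reagents that add atoms: dioxygen, O=O
Why: The porphyrin sensitises triplet oxygen to singlet oxygen, which adds as the 2π partner in a concerted suprafacial [4+2] cycloaddition to the ring-locked s-cis C1=C2–C3=C4 diene; the closest known reaction type is the photooxygenation of cyclohexa-1,3-dienes, including 5,6-trans-dioxygenated ones, to 2,3-dioxabicyclo[2.2.2]oct-5-enes. The only ring closed is the six-membered 1,2-dioxine O–C1–C2=C3–C4–O, formed by simultaneous C1–O and C4–O bonding at the diene termini, which moves the alkene to C2=C3. C1 and C4 are the new stereocenters: their cis relationship follows from the suprafacial mode, and their absolute sense from the face of attack, which is set by the existing C5 and C6 centers. The step needs attack on the face bearing the C6 hydroxyl and C5–H; the other face is blocked by the C5 silyl ether and the C7 silyloxymethyl arm, and in the aprotic solvent the free allylic tertiary hydroxyl can hydrogen-bond to the incoming oxygen, so steric and directing effects agree. It also needs cycloaddition to win over the ene reaction at C5–H, which the cisoid conjugated diene should secure at low temperature.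

Step 10
Reactants: 12 (1S,4R,7S,8S)-8-(TBS-oxy)-7-[(TBS-oxy)methyl]-2,3-dioxabicyclo[2.2.2]oct-5-en-7-ol
Product: 13 (1S,2S,3S,4R)-3-(TBS-oxy)-2-[(TBS-oxy)methyl]cyclohex-5-ene-1,2,4-triol (cis hydroxyls on C1 and C4)
Conditions: thiourea (1.5 equiv), MeOH (not dried), rt
Reagents that add atoms: none
Why: Thiourea reduces only the O–O bond of the endoperoxide under neutral conditions, so both C–O bonds and their configuration are kept (cis-ene-1,4-diol) and the base-induced Kornblum–DeLaMare rearrangement to a hydroxy enone is avoided.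

Step 11
Reactants: 13 (1S,2S,3S,4R)-3-(TBS-oxy)-2-[(TBS-oxy)methyl]cyclohex-5-ene-1,2,4-triol; 14 benzoyl chloride
Product: 15 (1R,4S,5S,6S)-6-(TBS-oxy)-5-hydroxy-5-[(TBS-oxy)methyl]cyclohex-2-ene-1,4-diyl dibenzoate
Conditions: BzCl (3 equiv), pyridine, DMAP (0.2 equiv), CH2Cl2, 0 °C → rt
Reagents that add atoms: benzoyl chloride (compound 14), O=C(Cl)c1ccccc1
Why: DMAP-catalysed acylation esterifies the two secondary allylic hydroxyls on C1 and C4, while the hindered tertiary C6 hydroxyl does not acylate at or below room temperature; no stereocenter is touched.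

Step 12
Reactants: 15 (1R,4S,5S,6S)-6-(TBS-oxy)-5-hydroxy-5-[(TBS-oxy)methyl]cyclohex-2-ene-1,4-diyl dibenzoate
Product: 16 (1R,4S,5R,6S)-5,6-dihydroxy-5-(hydroxymethyl)cyclohex-2-ene-1,4-diyl dibenzoate (the target)
Conditions: HF·pyridine (excess), pyridine, THF, 0 °C → rt
Reagents that add atoms: none
Why: Fluoride-induced desilylation under buffered, weakly acidic conditions cleaves both Si–O bonds without the basic alkoxide that would let a benzoate migrate to the freed C5 or C7 hydroxyl.

**Compound list**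
1 | buta-1,3-diene | C=CC=C | starting material
2 | methyl propiolate | COC(=O)C#C | starting material
3 | methyl cyclohexa-1,4-diene-1-carboxylate | COC(=O)C1=CCC=CC1 | intermediate
4 | (cyclohexa-1,4-dien-1-yl)methanol | OCC1=CCC=CC1 | intermediate
5 | [(1R,6R)-7-oxabicyclo[4.1.0]hept-3-en-1-yl]methanol | C1C=CC[C@H]2O[C@@]12CO | intermediate
6 | (1S,6R)-6-hydroxy-6-(hydroxymethyl)cyclohex-3-en-1-yl benzoate | C1C=CC[C@H](OC(=O)c2ccccc2)[C@]1(O)CO | intermediate
7 | (1R,2S)-1-(hydroxymethyl)cyclohex-4-ene-1,2-diol | C1C=CC[C@H](O)[C@]1(O)CO | intermediate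
8 | (1R,6S)-6-(TBS-oxy)-1-[(TBS-oxy)methyl]cyclohex-3-en-1-ol | C1C=CC[C@H](O[Si](C)(C)C(C)(C)C)[C@]1(O)CO[Si](C)(C)C(C)(C)C | intermediate
9 | (1R,2S,4S,5S)-4,5-dibromo-2-(TBS-oxy)-1-[(TBS-oxy)methyl]cyclohexan-1-ol | C1[C@H](Br)[C@@H](Br)C[C@H](O[Si](C)(C)C(C)(C)C)[C@]1(O)CO[Si](C)(C)C(C)(C)C | intermediate
10 | (1R,4S,6S)-4-bromo-6-(TBS-oxy)-1-[(TBS-oxy)methyl]cyclohex-2-en-1-ol | C1=C[C@@H](Br)C[C@H](O[Si](C)(C)C(C)(C)C)[C@]1(O)CO[Si](C)(C)C(C)(C)C | intermediate
11 | (1R,6S)-6-(TBS-oxy)-1-[(TBS-oxy)methyl]cyclohexa-2,4-dien-1-ol | C1=CC=C[C@H](O[Si](C)(C)C(C)(C)C)[C@]1(O)CO[Si](C)(C)C(C)(C)C | intermediate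
12 | (1S,4R,7S,8S)-8-(TBS-oxy)-7-[(TBS-oxy)methyl]-2,3-dioxabicyclo[2.2.2]oct-5-en-7-ol | O3[C@H]1C=C[C@@H](O3)[C@H](O[Si](C)(C)C(C)(C)C)[C@]1(O)CO[Si](C)(C)C(C)(C)C | intermediate
13 | (1S,2S,3S,4R)-3-(TBS-oxy)-2-[(TBS-oxy)methyl]cyclohex-5-ene-1,2,4-triol | O[C@H]1C=C[C@@H](O)[C@H](O[Si](C)(C)C(C)(C)C)[C@]1(O)CO[Si](C)(C)C(C)(C)C | intermediate
14 | benzoyl chloride | O=C(Cl)c1ccccc1 | starting material
15 | (1R,4S,5S,6S)-6-(TBS-oxy)-5-hydroxy-5-[(TBS-oxy)methyl]cyclohex-2-ene-1,4-diyl dibenzoate | O=C(O[C@H]1C=C[C@@H](OC(=O)c2ccccc2)[C@H](O[Si](C)(C)C(C)(C)C)[C@]1(O)CO[Si](C)(C)C(C)(C)C)c1ccccc1 | intermediate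
16 | (1R,4S,5R,6S)-5,6-dihydroxy-5-(hydroxymethyl)cyclohex-2-ene-1,4-diyl dibenzoate | O=C(O[C@H]1C=C[C@@H](OC(=O)c2ccccc2)[C@H](O)[C@]1(O)CO)c1ccccc1 | target

**Totals**
Total step count: 12. Longest linear sequence: 12 steps (1 and 2 to 16; benzoyl chloride 14 enters at step 11).

**Steps most likely to fail**

Step 8 (double dehydrobromination). The sequence may stall after the first elimination, lose the second HBr in a conjugate sense through C5–H to give a silyl dienol ether, or be diverted by intramolecular etherification of the free C6 hydroxyl onto the allylic bromide. The fallback sets out from 7 and returns at 11; it makes the diene on the fully acylated substrate class for which this elimination is established, and silylates afterwards. Triol 7 is peracetylated (Ac2O, Et3N, DMAP, CH2Cl2) to (1R,2S)-1-(acetoxymethyl)cyclohex-4-ene-1,2-diyl diacetate F5. Br2 in CH2Cl2 gives the trans-dibromide F6, and DBU in THF gives the diene triacetate F7. K2CO3 in MeOH releases (1R,6S)-1-(hydroxymethyl)cyclohexa-2,4-diene-1,6-diol F8, which TBSCl/imidazole silylates at O5 and O7 to give 11.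

Step 9 (photooxygenation). Facial selectivity may be poor, or hydrogen abstraction at C5–H (ene pathway) may compete with the cycloaddition. The fallback sets out from 11 and returns at 15; it installs the two oxygens one after the other on the same face. Hydroxyl-directed epoxidation with VO(acac)2/tBuOOH puts an oxirane on C1=C2 syn to the C6 hydroxyl, giving the vinyl epoxide (1S,2S,3S,6S)-3-(TBS-oxy)-2-[(TBS-oxy)methyl]-7-oxabicyclo[4.1.0]hept-4-en-2-ol F9. Pd(PPh3)4 (zerovalent palladium) with benzoic acid then effects a Tsuji–Trost 1,4-opening with net retention (double inversion) to the cis hydroxy benzoate (1R,4S,5S,6S)-6-(TBS-oxy)-4,5-dihydroxy-5-[(TBS-oxy)methyl]cyclohex-2-en-1-yl benzoate F10. Benzoylation of its C1 hydroxyl with 14 (pyridine, DMAP) gives 15.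

Step 4 (epoxide opening). Benzoate may attack the tertiary C6 instead of C5; because both regiochemistries give a trans-diol, this leak would produce the enantiomeric series and erode the enantiomeric purity. The fallback sets out from 4 and returns at 7; it uses intramolecular delivery at C6 on the opposite epoxide enantiomer. Alcohol 4 is epoxidised with L-(+)-diethyl tartrate in place of the D ligand to give [(1S,6S)-7-oxabicyclo[4.1.0]hept-3-en-1-yl]methanol F1. PhNCO/Et3N converts it into the phenylurethane [(1S,6S)-7-oxabicyclo[4.1.0]hept-3-en-1-yl]methyl N-phenylcarbamate F2. BF3·OEt2 in Et2O at −20 °C makes the carbamate carbonyl oxygen open the oxirane at C6 with inversion (five-membered ring closure), giving the cyclic iminocarbonate (5R,6S)-2-(phenylimino)-1,3-dioxaspiro[4.5]dec-8-en-6-ol F3. Dilute H2SO4 in the work-up hydrolyses it to the cyclic carbonate (5R,6S)-6-hydroxy-1,3-dioxaspiro[4.5]dec-8-en-2-one F4, and K2CO3/MeOH then gives 7.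

**Further compounds**
F1 | step 4 | [(1S,6S)-7-oxabicyclo[4.1.0]hept-3-en-1-yl]methanol | C1C=CC[C@@H]2O[C@]12CO
F2 | step 4 | [(1S,6S)-7-oxabicyclo[4.1.0]hept-3-en-1-yl]methyl N-phenylcarbamate | C1C=CC[C@@H]2O[C@]12COC(=O)Nc1ccccc1
F3 | step 4 | (5R,6S)-2-(phenylimino)-1,3-dioxaspiro[4.5]dec-8-en-6-ol | C1C=CC[C@H](O)[C@@]12OC(=Nc3ccccc3)OC2
F4 | step 4 | (5R,6S)-6-hydroxy-1,3-dioxaspiro[4.5]dec-8-en-2-one | C1C=CC[C@H](O)[C@@]12OC(=O)OC2
F5 | step 8 | (1R,2S)-1-(acetoxymethyl)cyclohex-4-ene-1,2-diyl diacetate | C1C=CC[C@H](OC(C)=O)[C@]1(OC(C)=O)COC(C)=O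
F6 | step 8 | (1R,2S,4S,5S)-1-(acetoxymethyl)-4,5-dibromocyclohexane-1,2-diyl diacetate | C1[C@H](Br)[C@@H](Br)C[C@H](OC(C)=O)[C@]1(OC(C)=O)COC(C)=O
F7 | step 8 | (1R,6S)-1-(acetoxymethyl)cyclohexa-2,4-diene-1,6-diyl diacetate | C1=CC=C[C@H](OC(C)=O)[C@]1(OC(C)=O)COC(C)=O
F8 | step 8 | (1R,6S)-1-(hydroxymethyl)cyclohexa-2,4-diene-1,6-diol | C1=CC=C[C@H](O)[C@]1(O)CO
F9 | step 9 | (1S,2S,3S,6S)-3-(TBS-oxy)-2-[(TBS-oxy)methyl]-7-oxabicyclo[4.1.0]hept-4-en-2-ol | O1[C@H]2C=C[C@H](O[Si](C)(C)C(C)(C)C)[C@](O)(CO[Si](C)(C)C(C)(C)C)[C@@H]12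
F10 | step 9 | (1R,4S,5S,6S)-6-(TBS-oxy)-4,5-dihydroxy-5-[(TBS-oxy)methyl]cyclohex-2-en-1-yl benzoate | O[C@H]1C=C[C@@H](OC(=O)c2ccccc2)[C@H](O[Si](C)(C)C(C)(C)C)[C@]1(O)CO[Si](C)(C)C(C)(C)C
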